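**Strategy**

The side chain is numbered C1′ (the CH2 on the hydroquinone ring) to C15′. Everything rests on the C1′–C2′ bond: the E-configured, methyl-bearing C2′=C3′ olefin beside the benzylic CH2 is read as a masked terminal alkyne. In one flask, zirconium-catalysed syn-methylalumination of the C2′≡C3′ triple bond of a C2′–C15′ alkynol (C5′ and C12′ carbinols already set by Brown propargyl- and allylboration of geranyl acetate-derived enals) creates the C3′ methyl group and the E geometry, and palladium-catalysed coupling of the alkenylalane with a bis-silylated 2,5-dihydroxy-3-methylbenzyl bromide forges C1′–C2′. Acetylation and global desilylation complete the synthesis.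

Key step: step 9

Assumption: the B-allenyl reagent of step 6 is taken to show the same facial preference as the B-allyl reagent made from the same α-pinene enantiomer (same cyclic six-membered transition state); the target is (5′S,12′R) with all three chain olefins E.

**Route**

Step 1
Reactants: 1 geranyl acetate
Product: 3 (2E,6E)-3,7-dimethyl-8-oxoocta-2,6-dien-1-yl acetate, via allylic alcohol 2 (not isolated)
Conditions: SeO2 (1.2 equiv), 95% EtOH, reflux
Reagents that add atoms: selenium dioxide, O=[Se]=O
Why: Riley allylic oxidation (ene reaction, then [2,3]-sigmatropic shift) attacks the E-methyl group of the remote, more electron-rich C6=C7 olefin, and the allylic alcohol 2 is oxidised on to the E-enal; the acetate deactivates the C2=C3 olefin.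

Step 2
Reactants: 3 (2E,6E)-3,7-dimethyl-8-oxoocta-2,6-dien-1-yl acetate
Product: 5 (2E,6E,8R)-3,7-dimethylundeca-2,6,10-triene-1,8-diol, via borinate 4 (not isolated)
Conditions: (+)-Ipc2BOMe (from (−)-α-pinene), allylMgBr, Et2O, 0 °C to rt; then 3, −78 °C; then 3 M NaOH, 30% H2O2, MeOH, 0 °C to rt
Reagents that add atoms: allylmagnesium bromide, C=CC[Mg]Br, transferred through B-allyldiisopinocampheylborane made in the flask, C=CCB([C@H]1C[C@H]2C[C@@H]([C@@H]1C)C2(C)C)[C@H]1C[C@H]2C[C@@H]([C@@H]1C)C2(C)C
Why: Brown allylboration through a chair-like six-membered transition state should deliver allyl to the Re face of the α-methyl enal and set the (R) carbinol (C12′ of the target) under reagent control; the alkaline peroxide work-up cleaves the boron residues and deliberately saponifies the primary allylic acetate.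

Step 3
Reactants: 5 (2E,6E,8R)-3,7-dimethylundeca-2,6,10-triene-1,8-diol
Product: 6 (2E,6E,8R)-8-hydroxy-3,7-dimethylundeca-2,6,10-trienal
Conditions: TEMPO (10 mol %), PhI(OAc)2 (1.1 equiv), CH2Cl2, rt
Reagents that add atoms: none
Why: Oxoammonium (TEMPO/PhI(OAc)2) oxidation is selective for the primary allylic alcohol over the hindered secondary one and should give the E-enal without E/Z isomerisation.

Step 4
Reactants: 6 (2E,6E,8R)-8-hydroxy-3,7-dimethylundeca-2,6,10-trienal
Product: 7 (2E,6E,8R)-8-(tert-butyldimethylsilyloxy)-3,7-dimethylundeca-2,6,10-trienal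
Conditions: TBSCl, imidazole, DMF, rt
Reagents that add atoms: tert-butyldimethylsilyl chloride, CC(C)(C)[Si](C)(C)Cl
Why: Standard silylation of the only hydroxyl; the silyl ether keeps this carbinol distinct from the one that is later acetylated and survives all following steps.

Step 5
Reactants: 7 (2E,6E,8R)-8-(tert-butyldimethylsilyloxy)-3,7-dimethylundeca-2,6,10-trienal
Product: 8 (2E,6E,8R)-8-(tert-butyldimethylsilyloxy)-3,7,11-trimethyldodeca-2,6,10-trienal
Conditions: second-generation Grubbs catalyst (H2IMes)(PCy3)Cl2Ru=CHPh (5 mol %), 2-methyl-2-butene (large excess), CH2Cl2, 40 °C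
Reagents that add atoms: 2-methyl-2-butene, CC=C(C)C
Why: Olefin cross-metathesis: only the monosubstituted terminal olefin engages the ruthenium carbene, and excess 2-methyl-2-butene caps it as the isopropylidene (prenyl) terminus, while the trisubstituted olefins and the enal are spectators.

Step 6
Reactants: 8 (2E,6E,8R)-8-(tert-butyldimethylsilyloxy)-3,7,11-trimethyldodeca-2,6,10-trienal
Product: 10 (4S,5E,9E,11R)-11-(tert-butyldimethylsilyloxy)-6,10,14-trimethylpentadeca-5,9,13-trien-1-yn-4-ol, via borinate 9 (not isolated)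
Conditions: (−)-Ipc2BOMe (from (+)-α-pinene), allenylMgBr, Et2O, −78 °C to rt; then 8, −100 °C; then 3 M NaOH, 30% H2O2, 0 °C to rt
Reagents that add atoms: allenylmagnesium bromide, C=C=C[Mg]Br, transferred through B-allenyldiisopinocampheylborane made in the flask, C=C=CB([C@@H]1C[C@@H]2C[C@H]([C@H]1C)C2(C)C)[C@@H]1C[C@@H]2C[C@H]([C@H]1C)C2(C)C
Why: Brown propargylboration: the allenylborane adds through a six-membered SE2′ transition state to the Si face of the enal in 1,2-fashion, which should give the homopropargylic alcohol with the (S) carbinol (C5′ of the target) under reagent control, independent of the remote silyloxy centre.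

Step 7
Reactants: 11 2,6-dimethylhydroquinone
Product: 12 1,4-bis(tert-butyldimethylsilyloxy)-2,6-dimethylbenzene
Conditions: TBSOTf (2.4 equiv), 2,6-lutidine, CH2Cl2, 0 °C to rt
Reagents that add atoms: tert-butyldimethylsilyl triflate, CC(C)(C)[Si](C)(C)OS(=O)(=O)C(F)(F)F
Why: The silyl triflate is reactive enough to silylate both phenols, including the one flanked by two methyl groups.

Step 8
Reactants: 12 1,4-bis(tert-butyldimethylsilyloxy)-2,6-dimethylbenzene
Product: 13 1-(bromomethyl)-2,5-bis(tert-butyldimethylsilyloxy)-3-methylbenzene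
Conditions: NBS (0.9 equiv), AIBN (5 mol %), PhCF3, 80 °C; unreacted 12 recycled
Reagents that add atoms: N-bromosuccinimide, O=C1CCC(=O)N1Br
Why: Wohl–Ziegler radical bromination of one of two equivalent benzylic methyl groups; the bulky silyl ethers attenuate and shield the ring, and non-polar radical conditions with sub-stoichiometric NBS should disfavour ring bromination and double bromination.

Step 9
Reactants: 10 (4S,5E,9E,11R)-11-(tert-butyldimethylsilyloxy)-6,10,14-trimethylpentadeca-5,9,13-trien-1-yn-4-ol; 13 1-(bromomethyl)-2,5-bis(tert-butyldimethylsilyloxy)-3-methylbenzene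
Product: 15 (2E,5S,6E,10E,12R)-1-[2,5-bis(tert-butyldimethylsilyloxy)-3-methylphenyl]-12-(tert-butyldimethylsilyloxy)-3,7,11,15-tetramethylhexadeca-2,6,10,14-tetraen-5-ol, via alkenylalane 14 (not isolated)
Conditions: Me3Al (4 equiv), Cp2ZrCl2 (0.5 equiv), CH2Cl2, 0 °C to rt; volatiles removed in vacuo; then 13 (1.2 equiv), Pd(PPh3)4 (5 mol %), THF, rt; aq. Rochelle salt work-up
Reagents that add atoms: trimethylaluminium, C[Al](C)C
Why: Negishi one-pot carboalumination–cross-coupling: a methylzirconocene species from Cp2ZrCl2 and Me3Al adds methyl and metal syn across the terminal triple bond of the aluminium alkoxide of 10 (methyl to internal C3′, metal to terminal C2′) and transmetalates to the (E)-alkenyldimethylalane 14; zerovalent palladium then inserts into the benzylic C–Br bond of 13, the alkenyl group moves from aluminium to palladium, and reductive elimination forms C1′–C2′ with retention of olefin geometry. The closest known reaction type is the carboalumination/benzylic-halide coupling used to attach polyprenyl chains to protected hydroquinone rings. No ring is closed and no stereocentre is created; C5′ and C12′ are untouched. The step needs regioselectivity (secured by the terminal alkyne, which places the metal on the CH carbon), E geometry (secured by syn addition and stereoretentive coupling, with the mixture kept at or below room temperature to avoid alkoxide-assisted isomerisation) and chemoselectivity (trisubstituted olefins, silyl ethers and the aluminium alkoxide are inert to methylzirconation, and excess Me3Al is pumped off so that alkenyl rather than methyl is transferred). Because the benzylic carbon is the electrophile and the olefin arrives ready-made, the allylic transposition and E/Z scrambling typical of aryl-nucleophile plus allyl-electrophile couplings cannot occur.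

Step 10
Reactants: 15 (2E,5S,6E,10E,12R)-1-[2,5-bis(tert-butyldimethylsilyloxy)-3-methylphenyl]-12-(tert-butyldimethylsilyloxy)-3,7,11,15-tetramethylhexadeca-2,6,10,14-tetraen-5-ol
Product: 16 (2E,5S,6E,10E,12R)-1-[2,5-bis(tert-butyldimethylsilyloxy)-3-methylphenyl]-12-(tert-butyldimethylsilyloxy)-3,7,11,15-tetramethylhexadeca-2,6,10,14-tetraen-5-yl acetate
Conditions: Ac2O, pyridine, DMAP (cat.), CH2Cl2, 0 °C to rt
Reagents that add atoms: acetic anhydride, CC(=O)OC(C)=O
Why: DMAP-catalysed acylation of the only free hydroxyl proceeds at oxygen with retention at C5′, all other oxygens being silylated.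

Step 11
Reactants: 16 (2E,5S,6E,10E,12R)-1-[2,5-bis(tert-butyldimethylsilyloxy)-3-methylphenyl]-12-(tert-butyldimethylsilyloxy)-3,7,11,15-tetramethylhexadeca-2,6,10,14-tetraen-5-yl acetate
Product: 17 (2E,5S,6E,10E,12R)-1-(2,5-dihydroxy-3-methylphenyl)-12-hydroxy-3,7,11,15-tetramethylhexadeca-2,6,10,14-tetraen-5-yl acetate (CNP0252507.1)
Conditions: TBAF (6 equiv), AcOH (6 equiv), THF, 0 °C to 40 °C, argon, degassed work-up
Reagents that add atoms: none
Why: Acetic acid-buffered fluoride desilylation should remove both aryl silyl ethers and the secondary silyl ether while the allylic acetate is inert under these near-neutral conditions; exclusion of air protects the hydroquinone from oxidation to the quinone.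

**Compound list**

1 | geranyl acetate, (2E)-3,7-dimethylocta-2,6-dien-1-yl acetate | CC(=O)OC/C=C(\C)CCC=C(C)C | starting material
2 | (2E,6E)-8-hydroxy-3,7-dimethylocta-2,6-dien-1-yl acetate (not isolated) | CC(=O)OC/C=C(\C)CC/C=C(\C)CO | intermediate
3 | (2E,6E)-3,7-dimethyl-8-oxoocta-2,6-dien-1-yl acetate | CC(=O)OC/C=C(\C)CC/C=C(\C)C=O | intermediate
4 | (2E,6E,8R)-8-(diisopinocampheylboranyloxy)-3,7-dimethylundeca-2,6,10-trien-1-yl acetate (not isolated) | CC(=O)OC/C=C(\C)CC/C=C(\C)[C@H](OB([C@H]1C[C@H]2C[C@@H]([C@@H]1C)C2(C)C)[C@H]1C[C@H]2C[C@@H]([C@@H]1C)C2(C)C)CC=C | intermediate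
5 | (2E,6E,8R)-3,7-dimethylundeca-2,6,10-triene-1,8-diol | OC/C=C(\C)CC/C=C(\C)[C@H](O)CC=C | intermediate
6 | (2E,6E,8R)-8-hydroxy-3,7-dimethylundeca-2,6,10-trienal | O=C/C=C(\C)CC/C=C(\C)[C@H](O)CC=C | intermediate
7 | (2E,6E,8R)-8-(tert-butyldimethylsilyloxy)-3,7-dimethylundeca-2,6,10-trienal | O=C/C=C(\C)CC/C=C(\C)[C@H](O[Si](C)(C)C(C)(C)C)CC=C | intermediate
8 | (2E,6E,8R)-8-(tert-butyldimethylsilyloxy)-3,7,11-trimethyldodeca-2,6,10-trienal | O=C/C=C(\C)CC/C=C(\C)[C@H](O[Si](C)(C)C(C)(C)C)CC=C(C)C | intermediate
9 | (4S,5E,9E,11R)-4-(diisopinocampheylboranyloxy)-11-(tert-butyldimethylsilyloxy)-6,10,14-trimethylpentadeca-5,9,13-trien-1-yne (not isolated) | C#CC[C@H](OB([C@@H]1C[C@@H]2C[C@H]([C@H]1C)C2(C)C)[C@@H]1C[C@@H]2C[C@H]([C@H]1C)C2(C)C)/C=C(\C)CC/C=C(\C)[C@H](O[Si](C)(C)C(C)(C)C)CC=C(C)C | intermediate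
10 | (4S,5E,9E,11R)-11-(tert-butyldimethylsilyloxy)-6,10,14-trimethylpentadeca-5,9,13-trien-1-yn-4-ol | C#CC[C@H](O)/C=C(\C)CC/C=C(\C)[C@H](O[Si](C)(C)C(C)(C)C)CC=C(C)C | intermediate
11 | 2,6-dimethylhydroquinone (2,6-dimethylbenzene-1,4-diol) | Cc1cc(O)cc(C)c1O | starting material
12 | 1,4-bis(tert-butyldimethylsilyloxy)-2,6-dimethylbenzene | Cc1cc(O[Si](C)(C)C(C)(C)C)cc(C)c1O[Si](C)(C)C(C)(C)C | intermediate
13 | 1-(bromomethyl)-2,5-bis(tert-butyldimethylsilyloxy)-3-methylbenzene | BrCc1cc(O[Si](C)(C)C(C)(C)C)cc(C)c1O[Si](C)(C)C(C)(C)C | intermediate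
14 | (E)-alkenyldimethylalane of 10 as its dimethylaluminium alkoxide (not isolated) | C[Al](C)O[C@H](/C=C(\C)CC/C=C(\C)[C@H](O[Si](C)(C)C(C)(C)C)CC=C(C)C)C/C(C)=C/[Al](C)C | intermediate
15 | (2E,5S,6E,10E,12R)-1-[2,5-bis(tert-butyldimethylsilyloxy)-3-methylphenyl]-12-(tert-butyldimethylsilyloxy)-3,7,11,15-tetramethylhexadeca-2,6,10,14-tetraen-5-ol | O[C@H](/C=C(\C)CC/C=C(\C)[C@H](O[Si](C)(C)C(C)(C)C)CC=C(C)C)C/C(C)=C/Cc1cc(O[Si](C)(C)C(C)(C)C)cc(C)c1O[Si](C)(C)C(C)(C)C | intermediate
16 | (2E,5S,6E,10E,12R)-1-[2,5-bis(tert-butyldimethylsilyloxy)-3-methylphenyl]-12-(tert-butyldimethylsilyloxy)-3,7,11,15-tetramethylhexadeca-2,6,10,14-tetraen-5-yl acetate | CC(=O)O[C@H](/C=C(\C)CC/C=C(\C)[C@H](O[Si](C)(C)C(C)(C)C)CC=C(C)C)C/C(C)=C/Cc1cc(O[Si](C)(C)C(C)(C)C)cc(C)c1O[Si](C)(C)C(C)(C)C | intermediate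
17 | (2E,5S,6E,10E,12R)-1-(2,5-dihydroxy-3-methylphenyl)-12-hydroxy-3,7,11,15-tetramethylhexadeca-2,6,10,14-tetraen-5-yl acetate | CC(=O)O[C@H](/C=C(\C)CC/C=C(\C)[C@H](O)CC=C(C)C)C/C(C)=C/Cc1cc(O)cc(C)c1O | target

**Count**

Total step count: 11. Longest linear sequence: 9 steps (steps 1 to 6, then 9, 10 and 11); steps 7 and 8 form the two-step aryl branch.

**Steps most likely to fail**

Step 9 (key step). The process at risk is transfer of the alkenyl group from an alane that is internally chelated by the C5′ aluminium alkoxide. Transmetalation may be slow, methyl transfer from residual Me3Al or homocoupling of the electron-rich benzylic bromide may compete, and the olefin geometry may erode through alkoxide-assisted isomerisation. The fallback reverses the polarity of the same bond formation; it sets out from 10 and comes back to the route at 16. The carboalumination of 10 is run as before and the alane 14 is quenched with I2 (THF, −30 °C) to give (1E,4S,5E,9E,11R)-11-(tert-butyldimethylsilyloxy)-1-iodo-2,6,10,14-tetramethylpentadeca-1,5,9,13-tetraen-4-ol F1. Acetylation (Ac2O, pyridine, DMAP) gives the corresponding 4-yl acetate F2. Bromide 13 is converted with zinc dust and LiCl in THF into [2,5-bis(tert-butyldimethylsilyloxy)-3-methylbenzyl]zinc bromide F3. Negishi coupling of F2 with F3 (Pd(PPh3)4, THF, rt) should give 16 directly, with the alkenyl iodide geometry retained and the acetate tolerated by the organozinc.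

Step 8. The process at risk is competing electrophilic bromination of the electron-rich ring and bromination of the second methyl group. The fallback builds the benzylic carbon at the aldehyde oxidation level instead of by radical C–H bromination. It does not set out from a numbered compound: it replaces 11 and 12 by commercial 2-hydroxy-3-methylbenzaldehyde F4 and comes back to the route at 13. Elbs persulfate oxidation (K2S2O8, aq. NaOH, 0 °C to rt) gives potassium 3-formyl-4-hydroxy-5-methylphenyl sulfate F5, which is hydrolysed (aq. HCl, 70 °C) to 2,5-dihydroxy-3-methylbenzaldehyde F6. Silylation (TBSCl, imidazole, DMF) gives 2,5-bis(tert-butyldimethylsilyloxy)-3-methylbenzaldehyde F7. Reduction with DIBAL-H (CH2Cl2, −78 °C, cold quench to avoid silyl migration) gives [2,5-bis(tert-butyldimethylsilyloxy)-3-methylphenyl]methanol F8. Appel bromination (CBr4, PPh3, CH2Cl2, 0 °C) gives 13.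

Step 6. The processes at risk are poor facial selectivity on the β,β-disubstituted enal, leakage to the allenyl carbinol, and racemic background addition by residual Grignard reagent at −100 °C. The fallback replaces the stoichiometric chiral borane by catalytic Brønsted-acid control; it sets out from 8 and comes back to the route at 10. Aldehyde 8 is treated with allenylboronic acid pinacol ester and the chiral phosphoric acid (S)-TRIP (3,3′-bis(2,4,6-triisopropylphenyl)-1,1′-binaphthyl-2,2′-diyl hydrogen phosphate, 5 mol %; enantiomer chosen by analogy with the sense known for allylboration) in toluene with 4 Å molecular sieves at 0 °C. This gives the (4S)-4-(pinacolboryloxy) derivative of 10 F9, which is hydrolysed on aqueous work-up to 10.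

**Further compounds**

F1 | step 9 | (1E,4S,5E,9E,11R)-11-(tert-butyldimethylsilyloxy)-1-iodo-2,6,10,14-tetramethylpentadeca-1,5,9,13-tetraen-4-ol | O[C@H](/C=C(\C)CC/C=C(\C)[C@H](O[Si](C)(C)C(C)(C)C)CC=C(C)C)C/C(C)=C/I
F2 | step 9 | (1E,4S,5E,9E,11R)-11-(tert-butyldimethylsilyloxy)-1-iodo-2,6,10,14-tetramethylpentadeca-1,5,9,13-tetraen-4-yl acetate | CC(=O)O[C@H](/C=C(\C)CC/C=C(\C)[C@H](O[Si](C)(C)C(C)(C)C)CC=C(C)C)C/C(C)=C/I
F3 | step 9 | [2,5-bis(tert-butyldimethylsilyloxy)-3-methylbenzyl]zinc bromide | Br[Zn]Cc1cc(O[Si](C)(C)C(C)(C)C)cc(C)c1O[Si](C)(C)C(C)(C)C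
F4 | step 8 | 2-hydroxy-3-methylbenzaldehyde | Cc1cccc(C=O)c1O
F5 | step 8 | potassium 3-formyl-4-hydroxy-5-methylphenyl sulfate | Cc1cc(OS(=O)(=O)[O-])cc(C=O)c1O.[K+]
F6 | step 8 | 2,5-dihydroxy-3-methylbenzaldehyde | Cc1cc(O)cc(C=O)c1O
F7 | step 8 | 2,5-bis(tert-butyldimethylsilyloxy)-3-methylbenzaldehyde | Cc1cc(O[Si](C)(C)C(C)(C)C)cc(C=O)c1O[Si](C)(C)C(C)(C)C
F8 | step 8 | [2,5-bis(tert-butyldimethylsilyloxy)-3-methylphenyl]methanol | Cc1cc(O[Si](C)(C)C(C)(C)C)cc(CO)c1O[Si](C)(C)C(C)(C)C
F9 | step 6 | (4S,5E,9E,11R)-11-(tert-butyldimethylsilyloxy)-6,10,14-trimethyl-4-(4,4,5,5-tetramethyl-1,3,2-dioxaborolan-2-yloxy)pentadeca-5,9,13-trien-1-yne | C#CC[C@H](OB1OC(C)(C)C(C)(C)O1)/C=C(\C)CC/C=C(\C)[C@H](O[Si](C)(C)C(C)(C)C)CC=C(C)C
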